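## Retrosynthetic overview

- Ring B, the seven-membered lactone-ether, is opened at the aryl ester C–O to give a diaryl ether seco-acid; it is closed last but one by lactonisation onto the ring C hydroxyl at Cb.
- The plan turns on ring C: a fully substituted resorcinol (Ca diaryl ether oxygen, Cb ester oxygen, Cc methyl, Cd phenol) fused through Ce and Cf to the lactol-lactone ring D, whose acetal carbon is the only stereocentre. Ring C is cut at Ca–Cf and Cd–Ce into a 4-aryloxy-1-methoxy-2-methyl-1,3-bis(trimethylsilyloxy)diene and a (5R)-3-bromo-5-alkoxyfuranone.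
- The diene is made from the ring A phenol (from atraric acid) by O-alkylation with methyl 4-bromo-2-methylacetoacetate and double silylation. The furanone is made from furfural by photooxygenation, acetalisation with (S)-1-phenylethanol, separation of the C5 epimers and bromination.
- Ring order: ring A is bought, ring D is made first and carries the stereocentre, ring C is formed by cycloaddition and aromatisation, ring B closes next, and the auxiliary is then removed by hydrogenolysis.

Key step: step 11

Assumption: the lactol carbon of a 3-hydroxyphthalide can epimerise through its ring-opened formyl acid, so the route assumes that it holds its (R) configuration under neutral, aprotic conditions, and that the two C5 epimers of the furanone acetal can be separated on silica.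

## Route

Step 1
Reactants: 1 atraric acid (methyl 2,4-dihydroxy-3,6-dimethylbenzoate)
Product: 2 methyl 2-hydroxy-4-methoxy-3,6-dimethylbenzoate
Conditions: MeI (1.1 equiv), K2CO3, acetone, reflux
Reagents that add atoms: iodomethane, CI
Why: Williamson O-methylation should occur only at the 4-hydroxyl, because the 2-hydroxyl is hydrogen-bonded to the ester carbonyl and flanked by two substituents.

Step 2
Reactants: 2 methyl 2-hydroxy-4-methoxy-3,6-dimethylbenzoate
Product: 3 2-hydroxy-4-methoxy-3,6-dimethylbenzoic acid
Conditions: KOH, DMSO/H2O, 80 °C; then cold dilute HCl to pH 3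
Reagents that add atoms: potassium hydroxide, [K+].[OH-]
Why: Saponification of the hindered methyl ester by poorly solvated hydroxide should give the salicylic acid, which is isolated cold to avoid decarboxylation.

Step 3
Reactants: 3 2-hydroxy-4-methoxy-3,6-dimethylbenzoic acid
Product: 4 allyl 2-hydroxy-4-methoxy-3,6-dimethylbenzoate
Conditions: allyl bromide, KHCO3, DMF, rt
Reagents that add atoms: allyl bromide, C=CCBr
Why: SN2 alkylation of the carboxylate, the only site that hydrogencarbonate deprotonates, should give the allyl ester and leave the hydrogen-bonded phenol free.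

Step 4
Reactants: 5 methyl 2-methylacetoacetate
Product: 7 methyl 4-bromo-2-methyl-3-oxobutanoate, via 2-bromo isomer 6 (not isolated)
Conditions: Br2 (1.0 equiv), CHCl3, 0 °C → rt, 16 h, HBr kept in solution; used crude
Reagents that add atoms: bromine, BrBr
Why: Electrophilic α-bromination first gives the 2-bromo ketoester, which the retained HBr should isomerise to the more stable 4-bromo compound (acid-mediated bromine migration known for 2-alkylacetoacetates).

Step 5
Reactants: 4 allyl 2-hydroxy-4-methoxy-3,6-dimethylbenzoate; 7 methyl 4-bromo-2-methyl-3-oxobutanoate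
Product: 8 allyl 4-methoxy-2-[(4-methoxy-3-methyl-2,4-dioxobutyl)oxy]-3,6-dimethylbenzoate
Conditions: NaH (2.1 equiv), DMF/THF, 0 °C; 7 added dropwise; rt; cold 1 M HCl quench
Reagents that add atoms: none
Why: Williamson ether synthesis in which the second equivalent of base holds the bromoketoester as its enolate, so the phenoxide displaces the primary bromide without attacking the ketone (the usual access to 4-aryloxyacetoacetates).

Step 6
Reactants: 8 allyl 4-methoxy-2-[(4-methoxy-3-methyl-2,4-dioxobutyl)oxy]-3,6-dimethylbenzoate
Product: 9 allyl 4-methoxy-2-{[4-methoxy-3-methyl-4-oxo-2-(trimethylsilyloxy)but-2-en-1-yl]oxy}-3,6-dimethylbenzoate (E/Z mixture)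
Conditions: Me3SiCl, Et3N, toluene, rt; filtered under argon
Reagents that add atoms: chlorotrimethylsilane, C[Si](C)(C)Cl
Why: O-silylation of the β-ketoester at its doubly activated position under amine base should give the β-silyloxy enoate (silyl enol ether formation).

Step 7
Reactants: 9 allyl 4-methoxy-2-{[4-methoxy-3-methyl-4-oxo-2-(trimethylsilyloxy)but-2-en-1-yl]oxy}-3,6-dimethylbenzoate
Product: 10 allyl 4-methoxy-2-{[4-methoxy-3-methyl-2,4-bis(trimethylsilyloxy)buta-1,3-dien-1-yl]oxy}-3,6-dimethylbenzoate (geometric isomers, used crude)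
Conditions: LiN(iPr)2 (1.1 equiv) added to 9 and Me3SiCl, THF, −78 °C → 0 °C; hexane, filtration under argon
Reagents that add atoms: chlorotrimethylsilane, C[Si](C)(C)Cl
Why: γ-Deprotonation of the silyloxy enoate at the aryloxymethylene group gives the extended lithium dienolate, which is silylated on oxygen as it forms (standard two-stage preparation of 1,3-bis(silyloxy)dienes), the in situ quench suppressing Dieckmann-type attack on the neighbouring allyl ester.

Step 8
Reactants: 11 furfural
Product: 12 5-hydroxyfuran-2(5H)-one (racemic)
Conditions: O2, visible light, methylene blue (cat.), MeOH, rt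
Reagents that add atoms: dioxygen, O=O
Why: Singlet-oxygen [4+2] cycloaddition to the furan gives an endoperoxide that methanol cleaves with loss of the formyl carbon as methyl formate (dye-sensitised photooxygenation of furfural).

Step 9
Reactants: 12 5-hydroxyfuran-2(5H)-one; 13 (S)-1-phenylethanol
Product: 14 (5R)-5-[(1S)-1-phenylethoxy]furan-2(5H)-one
Conditions: camphorsulfonic acid (cat.), benzene, 4 Å molecular sieves, 60 °C; chromatographic separation of the C5 epimers
Reagents that add atoms: none
Why: Acid-catalysed acetalisation of the pseudo-acid lactol gives both C5 epimers without useful selectivity, so the acetal configuration is fixed by isolating the (5R) diastereomer, while the (5S) diastereomer is returned to the same acid conditions, which re-equilibrate the acetal centre, and the mild sulfonic acid should leave the benzylic alcohol centre intact.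

Step 10
Reactants: 14 (5R)-5-[(1S)-1-phenylethoxy]furan-2(5H)-one
Product: 16 (5R)-3-bromo-5-[(1S)-1-phenylethoxy]furan-2(5H)-one, via dibromolactone 15 (not isolated)
Conditions: Br2, CH2Cl2, 0 °C → rt, dark; then Et3N, 0 °C
Reagents that add atoms: bromine, BrBr
Why: anti-Addition of bromine followed by E1cB loss of HBr through the lactone enolate should give the α-bromobutenolide (bromination–dehydrobromination), and brief contact with Et3N at 0 °C should not touch the C5 acetal hydrogen.

Step 11
Reactants: 10 allyl 4-methoxy-2-{[4-methoxy-3-methyl-2,4-bis(trimethylsilyloxy)buta-1,3-dien-1-yl]oxy}-3,6-dimethylbenzoate; 16 (5R)-3-bromo-5-[(1S)-1-phenylethoxy]furan-2(5H)-one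
Product: 19 allyl 2-{[(3R)-5,7-dihydroxy-6-methyl-1-oxo-3-[(1S)-1-phenylethoxy]-1,3-dihydroisobenzofuran-4-yl]oxy}-4-methoxy-3,6-dimethylbenzoate, via cycloadduct 17 (not isolated), via bis-silyl ether 18 (not isolated)
Conditions: 10 (1.5 equiv), toluene, rt → 60 °C; then DBU, rt; then Bu4NF/AcOH, THF, 0 °C
Reagents that add atoms: none
Why: Normal-demand Diels–Alder reaction followed by aromatisation: the aryloxy-bearing terminus of the bis(silyloxy)diene (future Ca), its most nucleophilic carbon, bonds to the β-carbon of the butenolide (future Cf) and the ketene acetal carbon (Cd) bonds to the brominated α-carbon (Ce), either concertedly or as a Mukaiyama–Michael addition followed by ring closure. Ring C is thereby closed by an intermolecular [4+2] cycloaddition onto the existing ring D, the closest analogy being the annulation of halogenated quinones, enones and butenolides by 1-alkoxy-1,3-bis(silyloxy)dienes. In cycloadduct 17 the mixed ketal at Cd should first lose methanol in a 1,4-sense (hydrogen from Ca), and the resulting bromocyclohexadiene, whose C–Br bond is allylic and donor-stabilised, should then give up HBr to DBU with aromatisation as the driving force; buffered fluoride finally desilylates bis-silyl ether 18 to 19. No new stereocentre survives, because the four sp3 ring carbons of 17 all become aromatic, so endo/exo and facial selectivity do not matter, and the acetal carbon is a spectator that keeps its (R) configuration because only base and buffered fluoride are used, never strong acid. The only selectivity needed is regiochemical, and it is secured by the matched polarisation of the two partners, with bromine placed on the carbon that becomes Ce.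

Step 12
Reactants: 19 allyl 2-{[(3R)-5,7-dihydroxy-6-methyl-1-oxo-3-[(1S)-1-phenylethoxy]-1,3-dihydroisobenzofuran-4-yl]oxy}-4-methoxy-3,6-dimethylbenzoate
Product: 20 2-{[(3R)-5,7-dihydroxy-6-methyl-1-oxo-3-[(1S)-1-phenylethoxy]-1,3-dihydroisobenzofuran-4-yl]oxy}-4-methoxy-3,6-dimethylbenzoic acid
Conditions: Pd(PPh3)4 (5 mol%), N-methylaniline, THF, rt; pH 4 buffer wash
Reagents that add atoms: none
Why: Tsuji–Trost deallylation, in which zerovalent palladium ionises the allyl ester to a π-allyl complex that the weakly basic amine captures, should free the acid under near-neutral conditions that spare the acetal, the lactone and the phenols.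

Step 13
Reactants: 20 2-{[(3R)-5,7-dihydroxy-6-methyl-1-oxo-3-[(1S)-1-phenylethoxy]-1,3-dihydroisobenzofuran-4-yl]oxy}-4-methoxy-3,6-dimethylbenzoic acid
Product: 21 depsidone (R)-acetal (the target carrying its lactol hydroxyl as the (S)-1-phenylethyl ether)
Conditions: DCC, 4-(dimethylamino)pyridine (cat.), CH2Cl2 (high dilution), 0 °C → rt
Reagents that add atoms: none
Why: Carbodiimide (Steglich-type) lactonisation onto the ring C hydroxyl ortho to the ether oxygen should close the seven-membered ring B, the other phenol being out of reach and hydrogen-bonded to the phthalide carbonyl (the established depsidone ring closure).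

Step 14
Reactants: 21 depsidone (R)-acetal
Product: 22 target depsidone (R)-lactol (CNP0255863.1)
Conditions: H2 (1 atm), 10% Pd/C, EtOAc, rt; filtration, evaporation below rt
Reagents that add atoms: none
Why: Catalytic hydrogenolysis cleaves the O–CH(CH3)Ph benzylic bond and no bond to the acetal carbon, so the (R) configuration should pass unchanged to the lactol, which is isolated under neutral aprotic conditions.

## Compound list

1 | atraric acid (methyl 2,4-dihydroxy-3,6-dimethylbenzoate) | COC(=O)c1c(C)cc(O)c(C)c1O | starting material
2 | methyl 2-hydroxy-4-methoxy-3,6-dimethylbenzoate | COC(=O)c1c(C)cc(OC)c(C)c1O | intermediate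
3 | 2-hydroxy-4-methoxy-3,6-dimethylbenzoic acid | OC(=O)c1c(C)cc(OC)c(C)c1O | intermediate
4 | allyl 2-hydroxy-4-methoxy-3,6-dimethylbenzoate | C=CCOC(=O)c1c(C)cc(OC)c(C)c1O | intermediate
5 | methyl 2-methylacetoacetate | COC(=O)C(C)C(C)=O | starting material
6 | methyl 2-bromo-2-methyl-3-oxobutanoate (not isolated) | COC(=O)C(C)(Br)C(C)=O | intermediate
7 | methyl 4-bromo-2-methyl-3-oxobutanoate (racemic) | COC(=O)C(C)C(=O)CBr | intermediate
8 | allyl 4-methoxy-2-[(4-methoxy-3-methyl-2,4-dioxobutyl)oxy]-3,6-dimethylbenzoate | COc1cc(C)c(C(=O)OCC=C)c(OCC(=O)C(C)C(=O)OC)c1C | intermediate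
9 | allyl 4-methoxy-2-{[4-methoxy-3-methyl-4-oxo-2-(trimethylsilyloxy)but-2-en-1-yl]oxy}-3,6-dimethylbenzoate (E/Z mixture) | COc1cc(C)c(C(=O)OCC=C)c(OCC(O[Si](C)(C)C)=C(C)C(=O)OC)c1C | intermediate
10 | allyl 4-methoxy-2-{[4-methoxy-3-methyl-2,4-bis(trimethylsilyloxy)buta-1,3-dien-1-yl]oxy}-3,6-dimethylbenzoate (geometric isomers) | COc1cc(C)c(C(=O)OCC=C)c(OC=C(O[Si](C)(C)C)C(C)=C(OC)O[Si](C)(C)C)c1C | intermediate
11 | furfural | O=Cc1ccco1 | starting material
12 | 5-hydroxyfuran-2(5H)-one (racemic) | O=C1C=CC(O)O1 | intermediate
13 | (S)-1-phenylethanol | C[C@H](O)c1ccccc1 | starting material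
14 | (5R)-5-[(1S)-1-phenylethoxy]furan-2(5H)-one | O=C1C=C[C@H](O[C@@H](C)c2ccccc2)O1 | intermediate
15 | (5R)-3,4-dibromo-5-[(1S)-1-phenylethoxy]dihydrofuran-2(3H)-one (3,4-trans, not isolated) | BrC1C(Br)[C@H](O[C@@H](C)c2ccccc2)OC1=O | intermediate
16 | (5R)-3-bromo-5-[(1S)-1-phenylethoxy]furan-2(5H)-one | BrC1=C[C@H](O[C@@H](C)c2ccccc2)OC1=O | intermediate
17 | cis-fused cycloadduct: ring A ether at C4 of 7a-bromo-7-methoxy-6-methyl-3-[(1S)-1-phenylethoxy]-5,7-bis(trimethylsilyloxy)-3a,4,7,7a-tetrahydroisobenzofuran-1(3H)-one, new ring bonds anti to the 1-phenylethoxy group, C4 and C7 as epimer mixtures (not isolated) | COc1cc(C)c(C(=O)OCC=C)c(OC2C(O[Si](C)(C)C)=C(C)C(OC)(O[Si](C)(C)C)[C@]3(Br)C(=O)O[C@@H](O[C@@H](C)c4ccccc4)[C@H]23)c1C | intermediate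
18 | allyl 4-methoxy-3,6-dimethyl-2-{[(3R)-6-methyl-1-oxo-3-[(1S)-1-phenylethoxy]-5,7-bis(trimethylsilyloxy)-1,3-dihydroisobenzofuran-4-yl]oxy}benzoate (not isolated) | COc1cc(C)c(C(=O)OCC=C)c(Oc2c(O[Si](C)(C)C)c(C)c(O[Si](C)(C)C)c3c2[C@H](O[C@@H](C)c4ccccc4)OC3=O)c1C | intermediate
19 | allyl 2-{[(3R)-5,7-dihydroxy-6-methyl-1-oxo-3-[(1S)-1-phenylethoxy]-1,3-dihydroisobenzofuran-4-yl]oxy}-4-methoxy-3,6-dimethylbenzoate | COc1cc(C)c(C(=O)OCC=C)c(Oc2c(O)c(C)c(O)c3c2[C@H](O[C@@H](C)c4ccccc4)OC3=O)c1C | intermediate
20 | 2-{[(3R)-5,7-dihydroxy-6-methyl-1-oxo-3-[(1S)-1-phenylethoxy]-1,3-dihydroisobenzofuran-4-yl]oxy}-4-methoxy-3,6-dimethylbenzoic acid | COc1cc(C)c(C(=O)O)c(Oc2c(O)c(C)c(O)c3c2[C@H](O[C@@H](C)c4ccccc4)OC3=O)c1C | intermediate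
21 | depsidone (R)-acetal: target with the lactol hydroxyl as its (S)-1-phenylethyl ether | COc1cc(C)c2c(c1C)Oc1c(c(C)c(O)c3c1[C@H](O[C@@H](C)c4ccccc4)OC3=O)OC2=O | intermediate
22 | target depsidone (R)-lactol (CNP0255863.1) | COc1cc(C)c2c(c1C)Oc1c(c(C)c(O)c3c1[C@H](O)OC3=O)OC2=O | target

## Step count and risks

Total steps: 14. Longest linear sequence: 10 steps (steps 1, 2, 3, 5, 6, 7, 11, 12, 13, 14).

**Step 11.** The tetrasubstituted diene may hydrolyse or lose its silyl groups before it cycloadds. Because bromine and the ring-fusion hydrogen of the adduct are cis, dehydrobromination may also stall, or give way to reductive loss of bromine or to elimination of the aryloxy group. The fallback sets out from diene 10 and the unbrominated butenolide 14. A thermal Diels–Alder reaction (toluene, 90 °C) followed by Bu4NF/AcOH should give the cis-fused 5,7-dioxo lactone F1. This is then dehydrogenated with 2,3-dichloro-5,6-dicyano-1,4-benzoquinone (dioxane, 60 °C): hydride abstraction from the ring-fusion carbon C3a of the β-keto lactone enol gives a cyclohexenedione that enolises to the resorcinol. The route is rejoined at 19.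

**Step 5.** The hindered, hydrogen-bonded phenoxide may alkylate slowly while the bromoketoester enolate cyclises to a furanone or condenses with itself. The fallback sets out from 4. Alkylation with tert-butyl bromoacetate (K2CO3, DMF, 60 °C) should give the aryloxyacetate tert-butyl ester F2, and CF3CO2H in CH2Cl2 frees the aryloxyacetic acid F3. Activation with carbonyldiimidazole and decarboxylative Claisen condensation with potassium methyl 2-methylmalonate (MgCl2, Et3N, MeCN; Masamune–Brooks conditions) then builds the β-ketoester. The route is rejoined at 8.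

**Step 14.** Hydrogenolysis of the hindered secondary benzylic ether may be slow, or may go on to reduce the benzylic acetal carbon of the phthalide, and the freed lactol may epimerise by ring-opening during isolation. The fallback sets out from 21 and replaces reductive cleavage by Lewis-acid heterolysis: BCl3 with pentamethylbenzene as cation trap, CH2Cl2, −78 °C, then cold pH 7 buffer. Ionisation should occur at the 1-phenylethyl carbon, which gives the better-stabilised cation, and not at the acyloxy-substituted acetal carbon. It arrives directly at 22 and makes no new intermediate.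

## Further compounds

F1 | step 11 | allyl 4-methoxy-3,6-dimethyl-2-{[6-methyl-1,5,7-trioxo-3-[(1S)-1-phenylethoxy]octahydroisobenzofuran-4-yl]oxy}benzoate (cis-fused, 3R acetal, enolisable centres unassigned) | COc1cc(C)c(C(=O)OCC=C)c(OC2C(=O)C(C)C(=O)C3C(=O)O[C@@H](O[C@@H](C)c4ccccc4)[C@H]23)c1C
F2 | step 5 | allyl 2-(2-tert-butoxy-2-oxoethoxy)-4-methoxy-3,6-dimethylbenzoate | COc1cc(C)c(C(=O)OCC=C)c(OCC(=O)OC(C)(C)C)c1C
F3 | step 5 | {2-[(allyloxy)carbonyl]-5-methoxy-3,6-dimethylphenoxy}acetic acid | COc1cc(C)c(C(=O)OCC=C)c(OCC(=O)O)c1C
F0 | step 14 | none | none
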